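**Retrosynthetic overview**
1. Target ⇒ phenol deacetylation, then a Stille disconnection of the C5'–prenyl bond, giving 5'-bromo-7,2'-diacetoxy-4'-methoxyisoflavone. The oxidation-sensitive prenyl group is attached only after all oxidative and acidic steps.
2. Bromoisoflavone ⇒ opening of ring C at O1–C2 to a 2-aryl-3,3-dimethoxypropan-1-one, then a retro 1,2-aryl shift to a 2'-hydroxychalcone.
3. Chalcone ⇒ Claisen–Schmidt aldol disconnection (the future C2–C3 bond) to 4-benzyloxy-2-hydroxyacetophenone and 2-benzyloxy-5-bromo-4-methoxybenzaldehyde.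
4. These two partners ⇒ 2,4-dihydroxyacetophenone and 2-hydroxy-4-methoxybenzaldehyde, by benzylation and by bromination plus benzylation.
5. Ring order: rings A and B are bought as arenes. The pyranone ring C is the only ring built, and it closes after the aldol and the aryl shift.

Assumption: the target has no stereocentre and no E/Z-isomeric double bond (the prenyl alkene carries two identical methyl groups). It is therefore one achiral compound and no enantioselective step is needed.

**Step 1**
Reactants: 1 2-hydroxy-4-methoxybenzaldehyde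
Product: 2 5-bromo-2-hydroxy-4-methoxybenzaldehyde
Conditions: Br2 (1.02 equiv), CH2Cl2, 0 °C to rt, 2 h
Reagents that add atoms: bromine, BrBr
Why: Electrophilic aromatic bromination goes to C5 because that position is para to the free OH, ortho to OMe and meta to CHO, and is much less crowded than C3 between the two oxygens.

**Step 2**
Reactants: 2 5-bromo-2-hydroxy-4-methoxybenzaldehyde
Product: 3 2-(benzyloxy)-5-bromo-4-methoxybenzaldehyde
Conditions: BnBr (1.2 equiv), K2CO3 (1.5 equiv), DMF, 60 °C, 4 h
Reagents that add atoms: benzyl bromide, BrCc1ccccc1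
Why: Williamson ether synthesis gives a benzyl ether that survives KOH, Tl(NO3)3 and hot HCl, so the ring B oxygen cannot later attack the acetal carbon and divert material to a 3-aroylbenzofuran.

**Step 3**
Reactants: 4 1-(2,4-dihydroxyphenyl)ethan-1-one (2,4-dihydroxyacetophenone)
Product: 5 1-[4-(benzyloxy)-2-hydroxyphenyl]ethan-1-one
Conditions: BnBr (1.05 equiv), K2CO3 (1.2 equiv), acetone, reflux, 6 h
Reagents that add atoms: benzyl bromide, BrCc1ccccc1
Why: This Williamson ether synthesis is regioselective because the 2-OH is hydrogen-bonded to the ketone and far less nucleophilic, so one equivalent of BnBr alkylates only the 4-OH.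

**Step 4**
Reactants: 5 1-[4-(benzyloxy)-2-hydroxyphenyl]ethan-1-one; 3 2-(benzyloxy)-5-bromo-4-methoxybenzaldehyde
Product: 7 (E)-1-[4-(benzyloxy)-2-hydroxyphenyl]-3-[2-(benzyloxy)-5-bromo-4-methoxyphenyl]prop-2-en-1-one (the 2'-hydroxychalcone), via racemic beta-hydroxy ketone 6 (not isolated)
Conditions: KOH (50% aq, 10 equiv), EtOH/THF 2:1, rt, 48 h; then ice, 2 M HCl
Reagents that add atoms: none
Why: In this Claisen–Schmidt crossed aldol condensation only the methyl ketone can enolise, the adduct loses water by E1cB to the thermodynamically favoured E-enone, and the racemic carbinol centre of 6 is erased in that dehydration.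

**Step 5**
Reactants: 7 the (E)-2'-hydroxychalcone
Product: 8 racemic 1-[4-(benzyloxy)-2-hydroxyphenyl]-2-[2-(benzyloxy)-5-bromo-4-methoxyphenyl]-3,3-dimethoxypropan-1-one
Conditions: Tl(NO3)3·3H2O (1.2 equiv), MeOH/CH2Cl2 3:1, rt, 16 h, dark; filter off TlNO3
Reagents that add atoms: methanol, CO
Why: In this oxidative chalcone rearrangement trivalent thallium and methanol add across the enone, loss of monovalent thallium is assisted by a 1,2-shift of the electron-rich para-methoxyaryl ring from C-beta to C-alpha, methanol traps the oxocarbenium ion as the dimethyl acetal, and the new stereocentre is racemic and vanishes in step 6.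

**Step 6**
Reactants: 8 the racemic dimethyl acetal
Product: 10 7-(benzyloxy)-3-[2-(benzyloxy)-5-bromo-4-methoxyphenyl]-4H-chromen-4-one, via 2-methoxyisoflavanone diastereomer mixture 9 (not isolated)
Conditions: 10% aq HCl, MeOH/1,4-dioxane, reflux, 3 h
Reagents that add atoms: none
Why: Acid-catalysed transacetalisation lets the ring A phenol close the six-membered ring on the acetal carbon, beta-elimination of methanol then gives the conjugated chromone and removes both stereocentres, and the benzyl ethers and the C–Br bond are inert to HCl in methanol.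

**Step 7**
Reactants: 10 7-(benzyloxy)-3-[2-(benzyloxy)-5-bromo-4-methoxyphenyl]-4H-chromen-4-one
Product: 11 3-(5-bromo-2-hydroxy-4-methoxyphenyl)-7-hydroxy-4H-chromen-4-one
Conditions: BCl3 (1 M in CH2Cl2, 6 equiv), pentamethylbenzene (6 equiv), CH2Cl2, −78 to −20 °C, 2 h; H2O quench
Reagents that add atoms: none
Why: In this Lewis-acid benzyl ether cleavage BCl3 ionises only the benzylic C–O bonds at low temperature, pentamethylbenzene captures the benzyl cation by Friedel–Crafts alkylation so it cannot C-benzylate the phenols, and the aryl methyl ether and the C–Br bond (which hydrogenolysis would endanger) stay intact.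

**Step 8**
Reactants: 11 3-(5-bromo-2-hydroxy-4-methoxyphenyl)-7-hydroxy-4H-chromen-4-one
Product: 12 3-[2-(acetyloxy)-5-bromo-4-methoxyphenyl]-4-oxo-4H-chromen-7-yl acetate
Conditions: Ac2O (4 equiv), pyridine, DMAP (5 mol %), rt, 3 h
Reagents that add atoms: acetic anhydride, CC(=O)OC(C)=O
Why: DMAP-catalysed O-acylation masks both acidic phenols, makes the bromoarene less electron-rich for oxidative addition, and installs groups that can be removed without acid so the prenyl alkene is never exposed to it.

**Step 9**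
Reactants: 12 the bromo diacetate; 13 tributyl(3-methylbut-2-en-1-yl)stannane
Product: 14 3-[2-(acetyloxy)-4-methoxy-5-(3-methylbut-2-en-1-yl)phenyl]-4-oxo-4H-chromen-7-yl acetate
Conditions: 13 (1.5 equiv), Pd(PPh3)4 (5 mol %), degassed DMF, 100 °C, 12 h
Reagents that add atoms: tributyl(3-methylbut-2-en-1-yl)stannane 13, CCCC[Sn](CCCC)(CCCC)CC=C(C)C
Why: In this Stille cross-coupling zerovalent palladium inserts into the C–Br bond, tin hands over the prenyl group, and reductive elimination from the eta-3 prenyl aryl palladium complex takes place at the unsubstituted terminus, giving the linear prenyl arene under neutral conditions that spare the acetates and the chromone.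

**Step 10**
Reactants: 14 the prenylated diacetate
Product: 15 7-hydroxy-3-[2-hydroxy-4-methoxy-5-(3-methylbut-2-en-1-yl)phenyl]-4H-chromen-4-one (target)
Conditions: K2CO3 (3 equiv), MeOH/THF 2:1, 0 °C to rt, 1 h; then 1 M HCl to pH 5
Reagents that add atoms: none
Why: Base-mediated methanolysis (transesterification) of aryl acetates is fast because phenoxides are good leaving groups, so both esters fall off under conditions too mild to open the pyranone ring or affect the prenyl alkene.

**Compound list**
1 | 2-hydroxy-4-methoxybenzaldehyde | COc1ccc(C=O)c(O)c1 | starting material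
2 | 5-bromo-2-hydroxy-4-methoxybenzaldehyde | COc1cc(O)c(C=O)cc1Br | intermediate
3 | 2-(benzyloxy)-5-bromo-4-methoxybenzaldehyde | COc1cc(OCc2ccccc2)c(C=O)cc1Br | intermediate
4 | 1-(2,4-dihydroxyphenyl)ethan-1-one | CC(=O)c1ccc(O)cc1O | starting material
5 | 1-[4-(benzyloxy)-2-hydroxyphenyl]ethan-1-one | CC(=O)c1ccc(OCc2ccccc2)cc1O | intermediate
6 | racemic 1-[4-(benzyloxy)-2-hydroxyphenyl]-3-[2-(benzyloxy)-5-bromo-4-methoxyphenyl]-3-hydroxypropan-1-one (aldol adduct, not isolated) | COc1cc(OCc2ccccc2)c(C(O)CC(=O)c2ccc(OCc3ccccc3)cc2O)cc1Br | intermediate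
7 | (E)-1-[4-(benzyloxy)-2-hydroxyphenyl]-3-[2-(benzyloxy)-5-bromo-4-methoxyphenyl]prop-2-en-1-one | COc1cc(OCc2ccccc2)c(/C=C/C(=O)c2ccc(OCc3ccccc3)cc2O)cc1Br | intermediate
8 | racemic 1-[4-(benzyloxy)-2-hydroxyphenyl]-2-[2-(benzyloxy)-5-bromo-4-methoxyphenyl]-3,3-dimethoxypropan-1-one | COc1cc(OCc2ccccc2)c(C(C(OC)OC)C(=O)c2ccc(OCc3ccccc3)cc2O)cc1Br | intermediate
9 | 7-(benzyloxy)-3-[2-(benzyloxy)-5-bromo-4-methoxyphenyl]-2-methoxychroman-4-one (racemic diastereomer mixture, not isolated) | COC1Oc2cc(OCc3ccccc3)ccc2C(=O)C1c1cc(Br)c(OC)cc1OCc1ccccc1 | intermediate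
10 | 7-(benzyloxy)-3-[2-(benzyloxy)-5-bromo-4-methoxyphenyl]-4H-chromen-4-one | COc1cc(OCc2ccccc2)c(-c2coc3cc(OCc4ccccc4)ccc3c2=O)cc1Br | intermediate
11 | 3-(5-bromo-2-hydroxy-4-methoxyphenyl)-7-hydroxy-4H-chromen-4-one | COc1cc(O)c(-c2coc3cc(O)ccc3c2=O)cc1Br | intermediate
12 | 3-[2-(acetyloxy)-5-bromo-4-methoxyphenyl]-4-oxo-4H-chromen-7-yl acetate | COc1cc(OC(C)=O)c(-c2coc3cc(OC(C)=O)ccc3c2=O)cc1Br | intermediate
13 | tributyl(3-methylbut-2-en-1-yl)stannane | CCCC[Sn](CCCC)(CCCC)CC=C(C)C | starting material
14 | 3-[2-(acetyloxy)-4-methoxy-5-(3-methylbut-2-en-1-yl)phenyl]-4-oxo-4H-chromen-7-yl acetate | COc1cc(OC(C)=O)c(-c2coc3cc(OC(C)=O)ccc3c2=O)cc1CC=C(C)C | intermediate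
15 | 7-hydroxy-3-[2-hydroxy-4-methoxy-5-(3-methylbut-2-en-1-yl)phenyl]-4H-chromen-4-one | COc1cc(O)c(-c2coc3cc(O)ccc3c2=O)cc1CC=C(C)C | target

**Total step count:** 10.
**Longest linear sequence:** 9 steps (1 → 2 → 3 → 7 → 8 → 10 → 11 → 12 → 14 → 15).

**Three steps most likely to fail**

Step 5 (oxidative aryl shift). The free ring A phenol can divert material to an aurone or flavone. The nitric acid formed can nitrate the electron-rich rings, and the chalcone is poorly soluble in methanol. The fallback sets out from 7 and comes back at 10, and it replaces the aryl shift by an aroyl shift in an epoxide. The chelated phenol of 7 is capped with NaH and MOMCl in DMF at 0 °C to give the 2'-O-methoxymethyl chalcone F1. Weitz–Scheffer epoxidation (30% H2O2, NaOH, MeOH/THF, 0 °C to rt) gives the racemic trans-epoxy ketone F2. BF3·OEt2 in CH2Cl2 at −20 °C opens the epoxide at the benzylic carbon, and a 1,2-aroyl migration gives the alpha-formyl deoxybenzoin F3. HCl in refluxing MeOH then removes the MOM group and cyclodehydrates to 10, where the route continues with the debenzylation.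

Step 9 (Stille prenylation). Oxidative addition into an ortho-alkoxy bromoarene can be slow, and prenyl transfer can give some branched (reverse-prenyl) isomer that is hard to separate. The fallback sets out from 12 and comes back at 14, and it builds the prenyl group in two operations with no regiochemical ambiguity. Coupling of 12 with allyltributylstannane (Pd(PPh3)4, toluene, 100 °C) gives the 5'-allyl diacetate F4. Olefin cross-metathesis of F4 with a large excess of 2-methylbut-2-ene (second-generation Grubbs catalyst, 5 mol %, CH2Cl2, 40 °C, sealed tube) gives 14.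

Step 7 (double debenzylation). BCl3 binds to the chromone carbonyl, so cleavage may stall at the monobenzyl stage. Forcing it risks C-benzylation or loss of the methyl ether, and hydrogenolysis is ruled out while the C–Br bond is present. The fallback sets out from 10 and comes back at 14, and it uses up the C–Br bond first so that hydrogenolysis becomes available. Sonogashira coupling of 10 with 2-methylbut-3-yn-2-ol (PdCl2(PPh3)2, CuI, Et3N/DMF, 80 °C) gives the propargylic alcohol F5. H2 over Pd/C (10 wt %, EtOAc/MeOH, rt, monitored to avoid reducing the C2–C3 double bond) saturates the alkyne and cleaves both benzyl ethers, giving the hydroxyisopentyl diphenol F6. Ac2O in pyridine acetylates only the two phenols to give the tertiary alcohol diacetate F7. Acid-catalysed dehydration (p-TsOH·H2O, toluene, 90 °C) gives the more substituted alkene 14, which goes on to the final deacetylation.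

**Further compounds**
F1 | step 5 | (E)-1-[4-(benzyloxy)-2-(methoxymethoxy)phenyl]-3-[2-(benzyloxy)-5-bromo-4-methoxyphenyl]prop-2-en-1-one | COCOc1cc(OCc2ccccc2)ccc1C(=O)/C=C/c1cc(Br)c(OC)cc1OCc1ccccc1
F2 | step 5 | racemic trans-[4-(benzyloxy)-2-(methoxymethoxy)phenyl]{3-[2-(benzyloxy)-5-bromo-4-methoxyphenyl]oxiran-2-yl}methanone (one enantiomer drawn) | COCOc1cc(OCc2ccccc2)ccc1C(=O)[C@@H]1O[C@H]1c1cc(Br)c(OC)cc1OCc1ccccc1
F3 | step 5 | racemic 3-[4-(benzyloxy)-2-(methoxymethoxy)phenyl]-2-[2-(benzyloxy)-5-bromo-4-methoxyphenyl]-3-oxopropanal | COCOc1cc(OCc2ccccc2)ccc1C(=O)C(C=O)c1cc(Br)c(OC)cc1OCc1ccccc1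
F4 | step 9 | 3-[2-(acetyloxy)-4-methoxy-5-(prop-2-en-1-yl)phenyl]-4-oxo-4H-chromen-7-yl acetate | COc1cc(OC(C)=O)c(-c2coc3cc(OC(C)=O)ccc3c2=O)cc1CC=C
F5 | step 7 | 7-(benzyloxy)-3-[2-(benzyloxy)-5-(3-hydroxy-3-methylbut-1-yn-1-yl)-4-methoxyphenyl]-4H-chromen-4-one | COc1cc(OCc2ccccc2)c(-c2coc3cc(OCc4ccccc4)ccc3c2=O)cc1C#CC(C)(C)O
F6 | step 7 | 7-hydroxy-3-[2-hydroxy-5-(3-hydroxy-3-methylbutyl)-4-methoxyphenyl]-4H-chromen-4-one | COc1cc(O)c(-c2coc3cc(O)ccc3c2=O)cc1CCC(C)(C)O
F7 | step 7 | 3-[2-(acetyloxy)-5-(3-hydroxy-3-methylbutyl)-4-methoxyphenyl]-4-oxo-4H-chromen-7-yl acetate | COc1cc(OC(C)=O)c(-c2coc3cc(OC(C)=O)ccc3c2=O)cc1CCC(C)(C)O
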